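The flavone is disconnected between pyranone carbon C2 and B-ring carbon C1′, so that an intact A/C chromone and a hydroquinone-derived arene are united late. The key step exploits two features. Ring A is fully substituted (C5–C8 all carry oxygen), so the chromone offers only C2–H and C3–H, and C2–H, adjacent to O1, is the one removed by a magnesium-free zinc amide. Ring B is a hydroquinone whose four C–H positions are equivalent, so bromohydroquinone supplies it without regiochemical ambiguity. One-pot C2–H zincation/Negishi coupling of 5,6,7,8-tetramethoxychromone with 1,4-bis(benzyloxy)-2-bromobenzene gives the complete skeleton; a single BCl3 operation then liberates all three hydroxyls.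

Key step: step 3

Remark: the target has no stereocentre and no stereogenic axis, so it is achiral and no stereocontrol is required. Acetophenone 1 is assumed to be a catalogue compound.

Step 1
Reactants: 1 1-(2-hydroxy-3,4,5,6-tetramethoxyphenyl)ethan-1-one
Product: 3 5,6,7,8-tetramethoxy-4H-chromen-4-one, via enaminone 2 (not isolated)
Conditions: Me2NCH(OMe)2, toluene, 110 °C; evaporate; then conc. HCl, CH2Cl2, 40 °C
Reagents that add atoms: N,N-dimethylformamide dimethyl acetal, COC(OC)N(C)C
Why: Enaminone route to chromones: the amide acetal condenses with the methyl ketone to give (E)-enaminone 2, and acid then triggers conjugate addition of the 2-hydroxyl and elimination of dimethylamine (addition–elimination, 6-endo closure), conditions under which the four aryl methyl ethers are inert.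

Step 2
Reactants: 4 2-bromobenzene-1,4-diol
Product: 5 1,4-bis(benzyloxy)-2-bromobenzene
Conditions: BnBr, K2CO3, DMF, 60 °C, N2
Reagents that add atoms: benzyl bromide, BrCc1ccccc1
Why: Williamson ether synthesis: both phenoxides of 4 are benzylated by SN2 displacement on benzyl bromide, while the aryl bromide is untouched and exclusion of air prevents oxidation to the quinone.

Step 3
Reactants: 3 5,6,7,8-tetramethoxy-4H-chromen-4-one; 5 1,4-bis(benzyloxy)-2-bromobenzene
Product: 7 2-[2,5-bis(benzyloxy)phenyl]-5,6,7,8-tetramethoxy-4H-chromen-4-one, via chromon-2-ylzinc chloride 6 (not isolated)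
Conditions: TMPZnCl·LiCl (1.2 equiv, Mg-free), THF, 25 °C; then 5, Pd(OAc)2 (2 mol %), SPhos (4 mol %), THF, 50 °C
Reagents that add atoms: TMPZnCl·LiCl, CC1(C)CCCC(C)(C)N1[Zn]Cl.[Li+].[Cl-] (its ZnCl unit is carried by intermediate 6 only)
Why: The hindered, LiCl-solubilised zinc amide removes the C2 proton of 3, the most acidic C–H (sp2 carbon bound to O1 and β to the C4 carbonyl), to give alkenylzinc 6, whose covalent C–Zn bond does not add to the carbonyl. Pd(0)/SPhos then inserts into the C–Br bond of 5, and transmetalation with 6 followed by reductive elimination forges the C2–C1′ bond (Negishi cross-coupling). The closest known reaction type is the deprotonative C2-zincation of chromones followed by Negishi arylation, a known entry to flavones. No ring is closed and no stereocentre is created. The selectivity needed is C2 over C3 metalation, which should be secured by the magnesium-free base (a Lewis acid on the C4 carbonyl would steer the amide to C3) and by ring A, whose positions C5–C8 are all substituted and offer no competing C–H. On the B-ring side no regiocontrol is needed because the bromine of 5 marks one of four equivalent hydroquinone positions, and the zinc amide is too weak a base to attack the benzylic ethers.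

Step 4
Reactants: 7 2-[2,5-bis(benzyloxy)phenyl]-5,6,7,8-tetramethoxy-4H-chromen-4-one
Product: 8 5-hydroxy-2-(2,5-dihydroxyphenyl)-6,7,8-trimethoxy-4H-chromen-4-one (5,2',5'-trihydroxy-6,7,8-trimethoxyflavone)
Conditions: BCl3 (6 equiv), C6HMe5 (6 equiv), CH2Cl2, −78 °C → rt; then MeOH, aq. HCl, Na2S2O4 wash, under argon
Reagents that add atoms: none
Why: Lewis-acid ether cleavage: BCl3 cleaves the two aryl benzyl ethers (benzyl cations trapped by pentamethylbenzene) and, through the six-membered boron chelate between the C4 carbonyl and O5, only the peri 5-methoxy group, while the unactivated 6-, 7- and 8-methoxy groups should remain.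

Compound list
1 | 1-(2-hydroxy-3,4,5,6-tetramethoxyphenyl)ethan-1-one | CC(=O)c1c(O)c(OC)c(OC)c(OC)c1OC | starting material
2 | (E)-3-(dimethylamino)-1-(2-hydroxy-3,4,5,6-tetramethoxyphenyl)prop-2-en-1-one | CN(C)/C=C/C(=O)c1c(O)c(OC)c(OC)c(OC)c1OC | intermediate (not isolated)
3 | 5,6,7,8-tetramethoxy-4H-chromen-4-one | COc1c(OC)c(OC)c2c(=O)ccoc2c1OC | intermediate
4 | 2-bromobenzene-1,4-diol (bromohydroquinone) | Oc1ccc(O)c(Br)c1 | starting material
5 | 1,4-bis(benzyloxy)-2-bromobenzene | Brc1cc(OCc2ccccc2)ccc1OCc1ccccc1 | intermediate
6 | chloro(5,6,7,8-tetramethoxy-4-oxo-4H-chromen-2-yl)zinc, as its LiCl complex | COc1c(OC)c(OC)c2c(=O)cc([Zn]Cl)oc2c1OC | intermediate (not isolated)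
7 | 2-[2,5-bis(benzyloxy)phenyl]-5,6,7,8-tetramethoxy-4H-chromen-4-one | COc1c(OC)c(OC)c2c(=O)cc(-c3cc(OCc4ccccc4)ccc3OCc3ccccc3)oc2c1OC | intermediate
8 | 5-hydroxy-2-(2,5-dihydroxyphenyl)-6,7,8-trimethoxy-4H-chromen-4-one | COc1c(OC)c(O)c2c(=O)cc(-c3cc(O)ccc3O)oc2c1OC | target

Total step count: 4
Longest linear sequence: 3 steps (steps 1, 3 and 4; step 2 is a one-step side branch).

Steps most likely to fail

Step 3 (key step). The deprotonation may lose regiocontrol if the 5-methoxy/C4-carbonyl pair guides the amide to C3, the pyranone may be opened by the amide, or transmetalation to the hindered ortho-alkoxyaryl palladium species may be slow and give way to homocoupling. The fallback reverses the polarity and needs no chromone metalation. It sets out from bromide 5: bromine–lithium exchange (n-BuLi, THF, −78 °C), trapping with B(OiPr)3 and acidic hydrolysis should give 2,5-bis(benzyloxy)phenylboronic acid F1. A Pd(II)-catalysed oxidative Heck-type arylation of chromone 3 with F1 (Pd(TFA)2 cat., Cu(OAc)2/O2 as reoxidant, DMSO/AcOH, 80 °C) then proceeds by transmetalation, aryl delivery to C2 through carbopalladation of C2=C3, and β-hydride elimination. It comes back to the route at 7.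

Step 4. Demethylation may run on to O6 once the 5-O–boron chelate has formed, or the 5-methoxy group may be cleaved incompletely at the low temperature that clean debenzylation needs. The electron-rich B ring may also be benzylated in a Friedel–Crafts sense, and the hydroquinone may oxidise in air during work-up. The fallback uses two orthogonal operations and sets out from 7. Hydrogenolysis (H2, Pd/C, EtOAc/MeOH, rt) should give 2-(2,5-dihydroxyphenyl)-5,6,7,8-tetramethoxy-4H-chromen-4-one F2. Chelation-controlled cleavage of the 5-methoxy group alone (AlCl3, MeCN, rt) then arrives at target 8.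

Step 1. Condensation of the di-ortho-substituted, twisted acetyl group with the amide acetal may be sluggish, the phenol may be O-methylated by the acetal, or the enaminone may cyclise incompletely. The fallback is a Claisen formylation that sets out from 1. Ethyl formate with NaH in THF, followed by acidification, should give 2-hydroxy-5,6,7,8-tetramethoxychroman-4-one F3, the cyclic hemiacetal of the β-keto aldehyde. Dehydration with catalytic H2SO4 in AcOH comes back to the route at 3.

Further compounds
F1 | step 3 | 2,5-bis(benzyloxy)phenylboronic acid | OB(O)c1cc(OCc2ccccc2)ccc1OCc1ccccc1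
F2 | step 4 | 2-(2,5-dihydroxyphenyl)-5,6,7,8-tetramethoxy-4H-chromen-4-one | COc1c(OC)c(OC)c2c(=O)cc(-c3cc(O)ccc3O)oc2c1OC
F3 | step 1 | 2-hydroxy-5,6,7,8-tetramethoxychroman-4-one (racemic hemiacetal) | OC1CC(=O)c2c(OC)c(OC)c(OC)c(OC)c2O1
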